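## Retrosynthetic overview

1. The ten-membered carbocycle is opened last at the (Z)-C1=C10 olefin: ring-closing metathesis of diene 18.
2. The C13 acetate comes from a C11 iodide (Stille hydroxymethylation, acetylation). The butenolide comes from γ-hydroxy ynoate 9 by syn-carbocupration (C7–C8), iodine trapping (C11–I) and lactonization (O–C12).
3. Ynoate 9 comes from enal 6 and methyl propiolate by catalytic asymmetric alkynylation (C6–C7, sets C6).
4. Enal 6 comes from (E)-4,4-dimethoxy-2-methylbut-2-enal 1 by Keck allylation (C2–C3, sets C3), propanoylation and acetal hydrolysis.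
5. Ring order: butenolide first (step 5), ten-membered carbocycle second (step 8).

Assumption: atom labels C1–C15 follow germacrane numbering of the target (C3 carries the propanoate, C6 the lactone oxygen, C13 the acetate), and aldehyde 1 is bought as the pure E isomer.

## Route

Step 1
Reactants: 1 (E)-4,4-dimethoxy-2-methylbut-2-enal; 2 allyltributylstannane
Product: 3 (4S,5E)-7,7-dimethoxy-5-methylhepta-1,5-dien-4-ol
Conditions: (S)-BINOL (20 mol %), Ti(OiPr)4 (10 mol %), 4 Å MS, CH2Cl2, −20 °C, 72 h; aq. NaHCO3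
Reagents that add atoms: allyltributylstannane 2, C=CC[Sn](CCCC)(CCCC)CCCC
Why: Keck asymmetric allylation, in which the (S)-BINOL–titanium Lewis acid directs 1,2-addition of the allylstannane to the Si face of the enal and so sets C3 as S, while the acetal and the E olefin are inert.

Step 2
Reactants: 3 (4S,5E)-7,7-dimethoxy-5-methylhepta-1,5-dien-4-ol; 4 propanoic anhydride
Product: 5 (4S,5E)-7,7-dimethoxy-5-methylhepta-1,5-dien-4-yl propanoate
Conditions: (EtCO)2O, pyridine, DMAP (cat.), CH2Cl2, 0 °C to rt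
Reagents that add atoms: propanoic anhydride 4, CCC(=O)OC(=O)CC
Why: DMAP-catalysed acylation (esterification) of the secondary allylic alcohol breaks no bond at C3, so the S configuration is retained.

Step 3
Reactants: 5 (4S,5E)-7,7-dimethoxy-5-methylhepta-1,5-dien-4-yl propanoate
Product: 6 (4S,5E)-5-methyl-7-oxohepta-1,5-dien-4-yl propanoate
Conditions: 1 M aq. HCl, THF, 0 °C, 1 h
Reagents that add atoms: water, O
Why: Acid-catalysed acetal hydrolysis through the allylic oxocarbenium ion is fast at 0 °C, leaves the propanoate intact and gives the thermodynamically preferred E enal.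

Step 4
Reactants: 6 (4S,5E)-5-methyl-7-oxohepta-1,5-dien-4-yl propanoate; 7 methyl propiolate
Product: 9 methyl (4R,5E,7S)-4-hydroxy-6-methyl-7-(propanoyloxy)deca-5,9-dien-2-ynoate, via alkynylzinc 8 (not isolated)
Conditions: 7 (3 equiv), Me2Zn (3 equiv), (S,S)-ProPhenol (20 mol %), Ph3PO (40 mol %), toluene, 4 °C, 48 h; aq. NH4Cl
Reagents that add atoms: methyl propiolate 7, C#CC(=O)OC
Why: Trost ProPhenol dinuclear-zinc asymmetric alkynylation, in which the methylzinc acetylide adds 1,2 to the Si face of the enal under control of the (S,S) ligand and sets C6 as R independently of the remote C3 centre, with esters and olefins tolerated.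

Step 5
Reactants: 9 methyl (4R,5E,7S)-4-hydroxy-6-methyl-7-(propanoyloxy)deca-5,9-dien-2-ynoate; 10 4-bromo-2-methylbut-1-ene
Product: 14 (1E,3S)-1-[(2R)-4-iodo-3-(3-methylbut-3-en-1-yl)-5-oxo-2,5-dihydrofuran-2-yl]-2-methylhexa-1,5-dien-3-yl propanoate, via Grignard reagent 11 (not isolated), via magnesium diorganocuprate 12 (not isolated), via open-chain iodo ester 13 (not isolated)
Conditions: 10 (5 equiv), Mg, THF, rt; CuBr·SMe2 (2.5 equiv), −78 to −40 °C; 9, −78 °C, 1 h; I2 (6 equiv), THF, −78 to −20 °C; aq. Na2S2O3/NH4Cl; PPTS (cat.), CH2Cl2, rt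
Reagents that add atoms: 4-bromo-2-methylbut-1-ene 10 (as its cuprate), C=C(C)CCBr; iodine, I-I
Why: Syn-carbocupration (conjugate addition) of the ynoate places the new C8 chain and copper cis and hence the C6 oxygen and the ester cis, so that iodinolysis of the alkenylcopper with retention and 5-exo lactonization give the fully substituted butenolide without breaking any bond at C6 or C3.

Step 6
Reactants: 14 (1E,3S)-1-[(2R)-4-iodo-3-(3-methylbut-3-en-1-yl)-5-oxo-2,5-dihydrofuran-2-yl]-2-methylhexa-1,5-dien-3-yl propanoate; 15 (tributylstannyl)methanol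
Product: 16 (1E,3S)-1-[(2R)-4-(hydroxymethyl)-3-(3-methylbut-3-en-1-yl)-5-oxo-2,5-dihydrofuran-2-yl]-2-methylhexa-1,5-dien-3-yl propanoate
Conditions: 15 (2 equiv), Pd2(dba)3 (5 mol %), AsPh3 (20 mol %), CuI (10 mol %), NMP, 45 °C
Reagents that add atoms: (tributylstannyl)methanol 15, OC[Sn](CCCC)(CCCC)CCCC
Why: Stille (Migita–Kosugi) cross-coupling of the electron-poor alkenyl iodide, with copper-assisted transmetalation allowing 45 °C so that zerovalent palladium does not ionize the hindered allylic C–O bonds at C3 and C6; no stereocentre takes part.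

Step 7
Reactants: 16 (1E,3S)-1-[(2R)-4-(hydroxymethyl)-3-(3-methylbut-3-en-1-yl)-5-oxo-2,5-dihydrofuran-2-yl]-2-methylhexa-1,5-dien-3-yl propanoate; 17 acetic anhydride
Product: 18 (1E,3S)-1-[(2R)-4-(acetoxymethyl)-3-(3-methylbut-3-en-1-yl)-5-oxo-2,5-dihydrofuran-2-yl]-2-methylhexa-1,5-dien-3-yl propanoate
Conditions: Ac2O, pyridine, CH2Cl2, 0 °C to rt
Reagents that add atoms: acetic anhydride 17, CC(=O)OC(C)=O
Why: Acetylation (esterification) of the primary allylic alcohol under weakly basic conditions, which do not deprotonate the γ-position C6 of the butenolide.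

Step 8
Reactants: 18 (1E,3S)-1-[(2R)-4-(acetoxymethyl)-3-(3-methylbut-3-en-1-yl)-5-oxo-2,5-dihydrofuran-2-yl]-2-methylhexa-1,5-dien-3-yl propanoate
Product: 19 (3S,6R)-13-acetoxy-3-(propanoyloxy)germacra-1(10)Z,4E,7(11)-trien-12,6-olide (CNP0238103.1)
Conditions: second-generation Grubbs catalyst RuCl2(=CHPh)(PCy3)(H2IMes) (15 mol %, in portions), toluene (1 mM), 80 °C, Ar sparge
Reagents that add atoms: none
Why: Ring-closing metathesis, in which the carbene formed at the monosubstituted C1 vinyl group closes onto the 1,1-disubstituted olefin (no small-ring alternative exists for this carbene), and the new trisubstituted olefin is expected to form as the less strained Z isomer in the ten-membered ring, with C3 and C6 untouched.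

## Compound list

1 | (E)-4,4-dimethoxy-2-methylbut-2-enal | O=C/C(C)=C/C(OC)OC | starting material
2 | allyltributylstannane | C=CC[Sn](CCCC)(CCCC)CCCC | starting material
3 | (4S,5E)-7,7-dimethoxy-5-methylhepta-1,5-dien-4-ol | C=CC[C@H](O)/C(C)=C/C(OC)OC | intermediate
4 | propanoic anhydride | CCC(=O)OC(=O)CC | starting material
5 | (4S,5E)-7,7-dimethoxy-5-methylhepta-1,5-dien-4-yl propanoate | C=CC[C@H](OC(=O)CC)/C(C)=C/C(OC)OC | intermediate
6 | (4S,5E)-5-methyl-7-oxohepta-1,5-dien-4-yl propanoate | C=CC[C@H](OC(=O)CC)/C(C)=C/C=O | intermediate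
7 | methyl propiolate (methyl prop-2-ynoate) | C#CC(=O)OC | starting material
8 | methyl 3-(methylzincio)prop-2-ynoate (alkynylzinc) | COC(=O)C#C[Zn]C | intermediate
9 | methyl (4R,5E,7S)-4-hydroxy-6-methyl-7-(propanoyloxy)deca-5,9-dien-2-ynoate | COC(=O)C#C[C@H](O)/C=C(C)/[C@H](CC=C)OC(=O)CC | intermediate
10 | 4-bromo-2-methylbut-1-ene | C=C(C)CCBr | starting material
11 | (3-methylbut-3-en-1-yl)magnesium bromide | C=C(C)CC[Mg]Br | intermediate
12 | bromomagnesium bis(3-methylbut-3-en-1-yl)cuprate | C=C(C)CC[Cu-]CCC(C)=C.[Mg+]Br | intermediate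
13 | methyl (2E,4R,5E,7S)-4-hydroxy-2-iodo-6-methyl-3-(3-methylbut-3-en-1-yl)-7-(propanoyloxy)deca-2,5,9-trienoate | COC(=O)/C(I)=C(CCC(C)=C)\[C@H](O)/C=C(C)/[C@H](CC=C)OC(=O)CC | intermediate
14 | (1E,3S)-1-[(2R)-4-iodo-3-(3-methylbut-3-en-1-yl)-5-oxo-2,5-dihydrofuran-2-yl]-2-methylhexa-1,5-dien-3-yl propanoate | O=C1O[C@H](/C=C(C)/[C@H](CC=C)OC(=O)CC)C(CCC(C)=C)=C1I | intermediate
15 | (tributylstannyl)methanol | OC[Sn](CCCC)(CCCC)CCCC | starting material
16 | (1E,3S)-1-[(2R)-4-(hydroxymethyl)-3-(3-methylbut-3-en-1-yl)-5-oxo-2,5-dihydrofuran-2-yl]-2-methylhexa-1,5-dien-3-yl propanoate | O=C1O[C@H](/C=C(C)/[C@H](CC=C)OC(=O)CC)C(CCC(C)=C)=C1CO | intermediate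
17 | acetic anhydride | CC(=O)OC(C)=O | starting material
18 | (1E,3S)-1-[(2R)-4-(acetoxymethyl)-3-(3-methylbut-3-en-1-yl)-5-oxo-2,5-dihydrofuran-2-yl]-2-methylhexa-1,5-dien-3-yl propanoate | O=C1O[C@H](/C=C(C)/[C@H](CC=C)OC(=O)CC)C(CCC(C)=C)=C1COC(C)=O | intermediate
19 | (3S,6R)-13-acetoxy-3-(propanoyloxy)germacra-1(10)Z,4E,7(11)-trien-12,6-olide | CCC(=O)O[C@H]1C/C=C(/C)CCC2=C(COC(C)=O)C(=O)O[C@@H]2/C=C/1C | target

## Step count and risks

Total step count: 8. Longest linear sequence: 8 steps (1 to 19); all other components are bought.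

The three steps most likely to fail are steps 8, 5 and 6.

Step 8 (ring-closing metathesis) is the main risk. Closing a ten-membered carbocycle onto a 1,1-disubstituted olefin may give oligomers or an E/Z mixture. The fallback reverses the order of ring formation, so that metathesis runs on a seco-ester without the fused lactone and the butenolide is closed last. It sets out from 9 and comes back at 19. Silylation of 9 (TBSCl, imidazole, DMF) gives the silyl ether F1. Carbocupration of this with cuprate 12 at −78 °C and iodine trapping gives the open-chain (E)-iodo enoate F2, which cannot lactonize. Stille coupling with 15 under the conditions of step 6 gives the allylic alcohol F3, and acetylation with 17 gives the acetate F4. Ring-closing metathesis with RuCl2(=CHPh)(PCy3)(H2IMes) at 1 mM then gives the ten-membered seco-ester F5, whose C5-bearing arm can rotate freely about C6–C7. HF·pyridine in THF removes the silyl group, and the freed C6 hydroxyl lactonizes onto the cis ester to give 19.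

Step 5 (carbocupration with iodine trapping) may suffer from incomplete iodination, from iodoetherification by the free alkoxide, or from attack of the cuprate on the allylic propanoate. The fallback forms the C11–C13 bond directly instead of going through the iodide. It sets out from 9 and comes back at 16, skipping 14 and step 6. After the same addition of cuprate 12 at −78 °C, the adduct is transmetalated with Et2AlCl and the resulting allenolate is trapped with monomeric formaldehyde (tandem conjugate addition–aldol). Acidic work-up with PPTS then lactonizes the cis isomer to 16. This variant forms no compound outside the list (none, F0).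

Step 6 (Stille hydroxymethylation) may be slow at the hindered tetrasubstituted carbon, or zerovalent palladium may ionize the allylic C6–O or C3–O bonds. The fallback is palladium-free and uses a polar organometallic. It sets out from 14 and comes back at 16. Iodine–magnesium exchange with iPrMgCl·LiCl (THF, −78 °C) gives the alkenylmagnesium species, which is quenched with DMF to give the aldehyde F6. Luche reduction (NaBH4, CeCl3·7H2O, MeOH, −40 °C) reduces only the formyl group and gives 16.

## Further compounds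

F1 | step 8 | methyl (4R,5E,7S)-4-[(tert-butyldimethylsilyl)oxy]-6-methyl-7-(propanoyloxy)deca-5,9-dien-2-ynoate | COC(=O)C#C[C@H](O[Si](C)(C)C(C)(C)C)/C=C(C)/[C@H](CC=C)OC(=O)CC
F2 | step 8 | methyl (2E,4R,5E,7S)-4-[(tert-butyldimethylsilyl)oxy]-2-iodo-6-methyl-3-(3-methylbut-3-en-1-yl)-7-(propanoyloxy)deca-2,5,9-trienoate | COC(=O)/C(I)=C(CCC(C)=C)\[C@H](O[Si](C)(C)C(C)(C)C)/C=C(C)/[C@H](CC=C)OC(=O)CC
F3 | step 8 | methyl (2Z,4R,5E,7S)-4-[(tert-butyldimethylsilyl)oxy]-2-(hydroxymethyl)-6-methyl-3-(3-methylbut-3-en-1-yl)-7-(propanoyloxy)deca-2,5,9-trienoate | COC(=O)/C(CO)=C(CCC(C)=C)\[C@H](O[Si](C)(C)C(C)(C)C)/C=C(C)/[C@H](CC=C)OC(=O)CC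
F4 | step 8 | methyl (2Z,4R,5E,7S)-2-(acetoxymethyl)-4-[(tert-butyldimethylsilyl)oxy]-6-methyl-3-(3-methylbut-3-en-1-yl)-7-(propanoyloxy)deca-2,5,9-trienoate | COC(=O)/C(COC(C)=O)=C(CCC(C)=C)\[C@H](O[Si](C)(C)C(C)(C)C)/C=C(C)/[C@H](CC=C)OC(=O)CC
F5 | step 8 | methyl (2Z)-3-acetoxy-2-[(2R,3E,5S,7Z)-2-[(tert-butyldimethylsilyl)oxy]-4,8-dimethyl-5-(propanoyloxy)cyclodeca-3,7-dien-1-ylidene]propanoate | CCC(=O)O[C@H]1C/C=C(/C)CC/C(=C(\COC(C)=O)C(=O)OC)[C@H](O[Si](C)(C)C(C)(C)C)/C=C/1C
F0 | step 5 | none | none
F6 | step 6 | (1E,3S)-1-[(2R)-4-formyl-3-(3-methylbut-3-en-1-yl)-5-oxo-2,5-dihydrofuran-2-yl]-2-methylhexa-1,5-dien-3-yl propanoate | O=C1O[C@H](/C=C(C)/[C@H](CC=C)OC(=O)CC)C(CCC(C)=C)=C1C=O
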